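**Assumptions**
- The target, 5,7,8,3',4',5'-hexamethoxyflavone (C21H22O8), has no stereocentres and is achiral. "Single enantiomer" therefore does not apply and no stereocontrol is needed.
- 1,2,3,5-Tetramethoxybenzene is taken as a catalogue chemical.

## Retrosynthetic overview
1. Both arene rings (A and B) are bought fully oxygenated. Only the pyranone C ring is built, and it is formed last.
2. Disconnect the C ring at O1–C2 and lower the C2=C3 oxidation level, giving a 2'-hydroxychalcone (forward: oxidative cyclisation).
3. Disconnect the chalcone at Cα=Cβ by Claisen–Schmidt, giving 2-hydroxy-3,4,6-trimethoxyacetophenone and 3,4,5-trimethoxybenzaldehyde.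
4. The acetophenone comes from Friedel–Crafts acetylation and in-situ ortho-demethylation of C2-symmetric 1,2,3,5-tetramethoxybenzene.
5. Atom mapping from acetophenone to flavone: C1→C4a, C2(OH)→C8a/O1, C3-OMe→8-OMe, C4-OMe→7-OMe, C5-H→H-6, C6-OMe→5-OMe.

## Route

**Step 1**
Reactants: 1, 1,2,3,5-tetramethoxybenzene; 2, acetyl chloride
Product: 3, 1-(2-hydroxy-3,4,6-trimethoxyphenyl)ethan-1-one (acetyl at C1, OH at C2, OMe at C3, C4 and C6, H at C5)
Conditions: AcCl (1.2 equiv), AlCl3 (2.5 equiv), dry Et2O, 0 °C → rt, about 24 h; then ice/2 M HCl; recrystallise from MeOH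
Reagents that add atoms: acetyl chloride, CC(=O)Cl (one O-methyl is lost as MeCl)
Why: This is a Friedel–Crafts acylation, and the two free ring positions are symmetry-equivalent, so only one ketone can form. AlCl3 chelated to the carbonyl then cleaves the crowded, out-of-plane ortho-OMe that sits between the acetyl and the C3-OMe, giving the H-bonded phenol. No stereocentre is formed.
Identity check: H-5 should show NOEs to two OMe groups. The unwanted 6-hydroxy-2,3,4-trimethoxy isomer would show an NOE to only one.

**Step 2**
Reactants: 3, 1-(2-hydroxy-3,4,6-trimethoxyphenyl)ethan-1-one; 4, 3,4,5-trimethoxybenzaldehyde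
Product: 5, (E)-1-(2-hydroxy-3,4,6-trimethoxyphenyl)-3-(3,4,5-trimethoxyphenyl)prop-2-en-1-one (the 2'-hydroxychalcone)
Conditions: 4 (1.1 equiv), 50% aq KOH (about 10 equiv), EtOH, rt, 24–48 h; then cold 2 M HCl to pH 3; filter and recrystallise from EtOH
Reagents that add atoms: 3,4,5-trimethoxybenzaldehyde, COc1cc(C=O)cc(OC)c1OC (water is lost)
Why: This is a Claisen–Schmidt aldol condensation between the only enolisable partner and a non-enolisable aldehyde, and E1cB dehydration gives the conjugated E-enone. Aryl methyl ethers are inert to KOH. Any flavanone formed by partial cyclisation is converted to the same product in Step 3.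

**Step 3**
Reactants: 5, the 2'-hydroxychalcone
Product: 6, Bannamurpanisin, 5,7,8-trimethoxy-2-(3,4,5-trimethoxyphenyl)-4H-chromen-4-one
Conditions: I2 (10 mol %), DMSO, 120–130 °C, 2–4 h; then ice/aq Na2S2O3; filter or extract with EtOAc; recrystallise from MeOH
Reagents that add atoms: none (net loss of 2 H; DMSO is the terminal oxidant)
Why: This is an I2/DMSO oxidative cyclisation. The 2'-OH adds 6-endo to the enone (oxa-Michael), α-iodination and HI elimination install C2=C3, and DMSO reoxidises HI to I2. Keeping I2 catalytic avoids C6 iodination and HI-induced 5-O-demethylation. With no free 5-OH, Wessely–Moser scrambling of the 5,7,8 pattern to 5,6,7 cannot occur. No stereocentre is present in the product.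

**Verification**
- Atom balance: 1 (C10H14O4) + C2H3O − H − CH3 + H gives 3 (C11H14O5).
- 3 + 4 (C10H12O4) − H2O gives 5 (C21H24O8).
- 5 − 2 H gives 6 (C21H22O8), which matches the target SMILES: 5-, 7-, 8-OMe with H-6 on ring A, H-3 on ring C, and 3',4',5'-OMe on ring B.

## Compound list
1 | 1,2,3,5-tetramethoxybenzene | COc1cc(OC)c(OC)c(OC)c1 | starting material
2 | acetyl chloride | CC(=O)Cl | starting material
3 | 1-(2-hydroxy-3,4,6-trimethoxyphenyl)ethan-1-one | CC(=O)c1c(O)c(OC)c(OC)cc1OC | intermediate
4 | 3,4,5-trimethoxybenzaldehyde | COc1cc(C=O)cc(OC)c1OC | starting material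
5 | (E)-2'-hydroxy-3,4,5,3',4',6'-hexamethoxychalcone | COc1cc(/C=C/C(=O)c2c(O)c(OC)c(OC)cc2OC)cc(OC)c1OC | intermediate
6 | Bannamurpanisin (5,7,8,3',4',5'-hexamethoxyflavone) | COc1cc(-c2cc(=O)c3c(OC)cc(OC)c(OC)c3o2)cc(OC)c1OC | target

## Summary
Total step count: 3
Longest linear sequence: 3

**Steps most likely to fail, in order of risk**
1. **Step 1.** The risks are cleavage of the wrong ortho-OMe, which would lead to the 5,6,7 series, or over-demethylation.
   Fallback: install the 8-oxygen late.
   - Condense commercial 2'-hydroxy-4',6'-dimethoxyacetophenone with 4 and cyclise with I2/DMSO to give 5,7,3',4',5'-pentamethoxyflavone.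
   - Brominate at C8 with NBS.
   - Carry out Cu-mediated Ullmann methoxylation (NaOMe, CuBr, DMF/MeOH).
2. **Step 3.** The risks are ring iodination, 5-O-demethylation, stalling at the flavanone, or aurone by-products.
   Fallback: avoid the oxidation with a Baker–Venkataraman sequence.
   - O-aroylate 3 with 3,4,5-trimethoxybenzoyl chloride in pyridine.
   - Migrate the acyl group with KOH/pyridine to give the 1,3-diketone.
   - Cyclodehydrate with H2SO4/AcOH.
3. **Step 2.** The risk is a sluggish aldol, because the ketone is di-ortho-substituted and deactivated as its phenoxide.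
   Fallback: bypass the aldol by acylating 1 directly with (E)-3,4,5-trimethoxycinnamoyl chloride (AlCl3 or BF3·OEt2). This Friedel–Crafts acylation with ortho-demethylation gives chalcone 5 in one operation.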